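## Retrosynthetic overview

- The target is a cyclohex-4-ene 1,6-oxide. The last operations are desilylation at O3, benzoylation at O2 and O7, and a hydroxyl-directed epoxidation of C1=C6, so the oxirane is the second and last ring formed.
- The six-membered carbocycle is opened at C4=C5 by ring-closing metathesis of two terminal vinyl groups; it is the first ring formed.
- The strategy rests on the quaternary oxirane carbon C1, the ring atom that carries C7 and is flanked by C2 and C6. C6–C1–C7 is the three-carbon chain of methyl propiolate, capped at C6 by a vinyl group (C5, C4 precursor side) and at C1 by the aldehyde carbon C2, all in one flask.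
- The aldehyde partner carries C2, C3 and C4 and comes from (R)-but-3-ene-1,2-diol by bis-silylation and selective oxidation of the primary silyl ether.

Key step: step 3

Assumption: (R)-but-3-ene-1,2-diol is taken as a purchasable enantiopure compound. Atom labels follow the target ring: C1 quaternary oxirane carbon, C2 CHOBz, C3 CHOH, C4=C5, C6 oxirane CH, C7 the CH2OBz carbon.

## Route

Step 1
Reactants: 1 (R)-but-3-ene-1,2-diol
Product: 2 (R)-3,4-bis(triethylsilyloxy)but-1-ene
Conditions: Et3SiCl (2.4 equiv), imidazole (4 equiv), CH2Cl2, 0 °C → rt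
Reagents that add atoms: chlorotriethylsilane, CC[Si](Cl)(CC)CC
Why: Imidazole-mediated silylation of both hydroxyls is routine and does not touch the stereocentre.

Step 2
Reactants: 2 (R)-3,4-bis(triethylsilyloxy)but-1-ene
Product: 4 (R)-2-(triethylsilyloxy)but-3-enal, via alkoxysulfonium chloride 3 (not isolated)
Conditions: (COCl)2 (4 equiv), DMSO (8 equiv), CH2Cl2, −78 → −40 °C, 30 min; then i-Pr2NEt, −78 → −40 °C; cold pH 7 buffer; short silica plug, used at once
Reagents that add atoms: none
Why: In this Swern oxidation applied directly to a bis-silyl ether, the chlorosulfonium salt should exchange only the less hindered primary Et3SiO group for the alkoxysulfonium unit, and elimination with a hindered amine in the cold then gives the aldehyde with the secondary silyl ether and the C3 configuration intact.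

Step 3
Reactants: 4 (R)-2-(triethylsilyloxy)but-3-enal; 5 vinylmagnesium bromide; 6 methyl propiolate
Product: 9 methyl (2E)-2-[(1S,2R)-1-hydroxy-2-(triethylsilyloxy)but-3-en-1-yl]penta-2,4-dienoate, via vinylcopper 7 (not isolated), via α-cuprio dienoate 8 (not isolated)
Conditions: 5 (1.3 equiv), CuBr·SMe2 (1.3 equiv), THF, −78 → −45 → −78 °C; 6 (1.2 equiv), −78 °C, 1 h; 4 (1.0 equiv) in THF, −78 °C, 2 h; aq. NH4Cl at −78 °C
Reagents that add atoms: vinylmagnesium bromide (5), C=C[Mg]Br; methyl propiolate (6), C#CC(=O)OC
Why: Transmetalation of 5 with CuBr·SMe2 gives vinylcopper 7, which adds syn across the triple bond of 6 (carbocupration, vinyl to the β-carbon C6 and copper to the α-carbon C1), and the α-cuprio dienoate 8 then attacks the aldehyde carbon of 4 in an aldol-type addition assisted by the MgBr2 present, so that C5–C6 and C1–C2 are formed in one flask. The closest known reaction type is the tandem organocopper conjugate addition to propiolate esters with aldehyde trapping, which gives β-substituted Morita–Baylis–Hillman-type adducts. No ring is closed in this step. C2 is the only new stereocentre and should be set by Felkin–Anh (polar) control from C3: the nucleophile enters anti to the C3–OSiEt3 bond, which gives the 2,3-anti relation that becomes cis on the ring, while C3 is carried in from 4. The step needs retention of the syn-addition geometry, so that C2 and C5 sit cis on C1=C6 (vinyl trans to the ester), and Felkin–Anh attack in preference to chelate attack; the first is secured by holding 8 at −78 °C until the aldehyde is consumed, the second by the bulky, weakly coordinating triethylsilyl ether in THF. Quenching cold should also prevent silyl migration from O3 to the new C2 alkoxide.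

Step 4
Reactants: 9 methyl (2E)-2-[(1S,2R)-1-hydroxy-2-(triethylsilyloxy)but-3-en-1-yl]penta-2,4-dienoate
Product: 10 methyl (5R,6S)-6-hydroxy-5-(triethylsilyloxy)cyclohexa-1,3-diene-1-carboxylate
Conditions: second-generation Grubbs catalyst (H2IMes)(PCy3)Cl2Ru=CHPh (5 mol %), CH2Cl2 (0.005 M), 40 °C
Reagents that add atoms: none
Why: Ring-closing metathesis of the two terminal vinyl groups should close the six-membered carbocycle at C4=C5 with loss of ethylene, since the trisubstituted ester-bearing C1=C6 alkene is inert to the ruthenium carbene and no stereocentre is involved.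

Step 5
Reactants: 10 methyl (5R,6S)-6-hydroxy-5-(triethylsilyloxy)cyclohexa-1,3-diene-1-carboxylate
Product: 11 (1S,6R)-2-(hydroxymethyl)-6-(triethylsilyloxy)cyclohexa-2,4-dien-1-ol
Conditions: i-Bu2AlH (3.5 equiv), CH2Cl2, −78 °C; aq. sodium potassium tartrate
Reagents that add atoms: none
Why: DIBAL-H 1,2-reduction of the conjugated ester should give the primary allylic alcohol at C7, with one equivalent of hydride consumed by the free C2 hydroxyl and the silyl ether and diene left untouched.

Step 6
Reactants: 11 (1S,6R)-2-(hydroxymethyl)-6-(triethylsilyloxy)cyclohexa-2,4-dien-1-ol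
Product: 12 (1R,2R,3R,6S)-1-(hydroxymethyl)-3-(triethylsilyloxy)-7-oxabicyclo[4.1.0]hept-4-en-2-ol
Conditions: VO(acac)2 (5 mol %), t-BuOOH (1.2 equiv, in decane), CH2Cl2, 0 °C
Reagents that add atoms: tert-butyl hydroperoxide, CC(C)(C)OO
Why: In this vanadium-catalysed hydroxyl-directed epoxidation the vanadate ester of the allylic C2 hydroxyl (with the C7 hydroxyl) should deliver oxygen to the proximal C1=C6 alkene on the face syn to C2–OH, setting C1 and C6, while C4=C5, flanked only by the silyl ether, reacts much more slowly.

Step 7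
Reactants: 12 (1R,2R,3R,6S)-1-(hydroxymethyl)-3-(triethylsilyloxy)-7-oxabicyclo[4.1.0]hept-4-en-2-ol; 13 benzoyl chloride
Product: 14 [(1S,2R,3R,6S)-2-(benzoyloxy)-3-(triethylsilyloxy)-7-oxabicyclo[4.1.0]hept-4-en-1-yl]methyl benzoate
Conditions: BzCl (3 equiv), pyridine, DMAP (0.1 equiv), CH2Cl2, 0 °C → rt
Reagents that add atoms: benzoyl chloride (13), O=C(Cl)c1ccccc1
Why: DMAP-catalysed acylation should esterify the primary C7 and the secondary C2 hydroxyl under weakly basic conditions that leave the vinyl epoxide and the silyl ether intact.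

Step 8
Reactants: 14 [(1S,2R,3R,6S)-2-(benzoyloxy)-3-(triethylsilyloxy)-7-oxabicyclo[4.1.0]hept-4-en-1-yl]methyl benzoate
Product: 15 [(1S,2R,3R,6S)-2-(benzoyloxy)-3-hydroxy-7-oxabicyclo[4.1.0]hept-4-en-1-yl]methyl benzoate
Conditions: Bu4NF (1.5 equiv), AcOH (1.5 equiv), THF, 0 °C
Reagents that add atoms: none
Why: Fluoride cleavage of the triethylsilyl ether buffered with acetic acid keeps the medium near neutral, so neither benzoate migration from O2 to the cis O3 nor opening of the vinyl epoxide is expected.

## Compound list

1 | (R)-but-3-ene-1,2-diol | OC[C@H](O)C=C | starting material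
2 | (R)-3,4-bis(triethylsilyloxy)but-1-ene | CC[Si](CC)(CC)OC[C@H](O[Si](CC)(CC)CC)C=C | intermediate
3 | dimethyl{[(2R)-2-(triethylsilyloxy)but-3-en-1-yl]oxy}sulfonium chloride | C[S+](C)OC[C@H](O[Si](CC)(CC)CC)C=C.[Cl-] | intermediate
4 | (R)-2-(triethylsilyloxy)but-3-enal | O=C[C@H](O[Si](CC)(CC)CC)C=C | intermediate
5 | vinylmagnesium bromide | C=C[Mg]Br | starting material
6 | methyl propiolate | C#CC(=O)OC | starting material
7 | vinylcopper (as its MgBr2 complex) | C=C[Cu] | intermediate
8 | methyl (2Z)-2-cupriopenta-2,4-dienoate (vinyl cis to copper) | C=C/C=C(\[Cu])C(=O)OC | intermediate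
9 | methyl (2E)-2-[(1S,2R)-1-hydroxy-2-(triethylsilyloxy)but-3-en-1-yl]penta-2,4-dienoate (C5 vinyl cis to C2) | C=C/C=C(/C(=O)OC)[C@H](O)[C@H](O[Si](CC)(CC)CC)C=C | intermediate
10 | methyl (5R,6S)-6-hydroxy-5-(triethylsilyloxy)cyclohexa-1,3-diene-1-carboxylate | COC(=O)C1=CC=C[C@@H](O[Si](CC)(CC)CC)[C@H]1O | intermediate
11 | (1S,6R)-2-(hydroxymethyl)-6-(triethylsilyloxy)cyclohexa-2,4-dien-1-ol | OCC1=CC=C[C@@H](O[Si](CC)(CC)CC)[C@H]1O | intermediate
12 | (1R,2R,3R,6S)-1-(hydroxymethyl)-3-(triethylsilyloxy)-7-oxabicyclo[4.1.0]hept-4-en-2-ol (oxirane O, O2 and O3 on one face) | OC[C@]12O[C@H]1C=C[C@@H](O[Si](CC)(CC)CC)[C@H]2O | intermediate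
13 | benzoyl chloride | O=C(Cl)c1ccccc1 | starting material
14 | [(1S,2R,3R,6S)-2-(benzoyloxy)-3-(triethylsilyloxy)-7-oxabicyclo[4.1.0]hept-4-en-1-yl]methyl benzoate | O=C(OC[C@]12O[C@H]1C=C[C@@H](O[Si](CC)(CC)CC)[C@H]2OC(=O)c1ccccc1)c1ccccc1 | intermediate
15 | [(1S,2R,3R,6S)-2-(benzoyloxy)-3-hydroxy-7-oxabicyclo[4.1.0]hept-4-en-1-yl]methyl benzoate | O=C(OC[C@]12O[C@H]1C=C[C@@H](O)[C@H]2OC(=O)c1ccccc1)c1ccccc1 | target

## Step count and risks

Total step count: 8. Longest linear sequence: 8 steps (1 → 15).

Steps most likely to fail: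

1. Step 3. The alkenylcopper may isomerise through its allenoate form if the aldol is slow, giving the wrong C1=C6 geometry. Chelate-controlled attack may compete with Felkin–Anh attack and erode the C2 selectivity, and a vinyl group may transfer directly to the aldehyde. Fallback: the two bond formations are separated. The α-cuprio dienoate 8 is generated from 5 and 6 as in step 3 and quenched with I2 at −78 °C to give methyl (2Z)-2-iodopenta-2,4-dienoate F1, whose geometry can be checked and purified. F1 is then coupled with 4 in a Nozaki–Hiyama–Kishi reaction (CrCl2, NiCl2 cat., DMF, rt). The alkenylchromium species keeps its geometry, is not basic and should add to the α-silyloxy aldehyde with Felkin–Anh preference. The route is rejoined at 9.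

2. Step 2. The amine stage may cause α-epimerisation or migration of the vinyl double bond into conjugation with the aldehyde, and the two silyl ethers may be discriminated incompletely. Fallback: from 2, selective acid methanolysis of the primary silyl ether (PPTS, MeOH/CH2Cl2, −20 °C) gives (R)-2-(triethylsilyloxy)but-3-en-1-ol F2. F2 is oxidised with Dess–Martin periodinane and NaHCO3 in CH2Cl2 at 0 °C, without any amine base. The route is rejoined at 4.

3. Step 6. Oxidation may occur at C4=C5 or twice, and the Lewis-acidic vanadium centre may open the vinyl epoxide or promote dehydrative aromatisation of the dienol. Fallback: the oxirane is installed before the carbocycle. From 9, i-Bu2AlH reduction (CH2Cl2, −78 °C) gives the acyclic dienediol (2Z)-2-[(1S,2R)-1-hydroxy-2-(triethylsilyloxy)but-3-en-1-yl]penta-2,4-dien-1-ol F3. Sharpless asymmetric epoxidation of its primary allylic alcohol (Ti(OiPr)4, L-(+)-diisopropyl tartrate, t-BuOOH, 4 Å molecular sieves, CH2Cl2, −20 °C) should deliver oxygen under reagent control to the required face of C1=C6 and give (1R,2R)-1-[(2R,3S)-3-ethenyl-2-(hydroxymethyl)oxiran-2-yl]-2-(triethylsilyloxy)but-3-en-1-ol F4. Ring-closing metathesis of F4 with (H2IMes)(PCy3)Cl2Ru=CHPh in CH2Cl2 at 40 °C closes C4=C5, so no cyclohexadiene is exposed to an oxidant. The route is rejoined at 12.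

Further compounds

F1 | step 3 | methyl (2Z)-2-iodopenta-2,4-dienoate | C=C/C=C(\I)C(=O)OC
F2 | step 2 | (R)-2-(triethylsilyloxy)but-3-en-1-ol | OC[C@H](O[Si](CC)(CC)CC)C=C
F3 | step 6 | (2Z)-2-[(1S,2R)-1-hydroxy-2-(triethylsilyloxy)but-3-en-1-yl]penta-2,4-dien-1-ol | C=C/C=C(/CO)[C@H](O)[C@H](O[Si](CC)(CC)CC)C=C
F4 | step 6 | (1R,2R)-1-[(2R,3S)-3-ethenyl-2-(hydroxymethyl)oxiran-2-yl]-2-(triethylsilyloxy)but-3-en-1-ol | OC[C@@]1(O[C@H]1C=C)[C@H](O)[C@H](O[Si](CC)(CC)CC)C=C
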